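## Analysis of the target

The target is a C15 diester on the longipinane skeleton, tricyclo[5.4.0.0^{2,8}]undecane. Locants used below follow the SMILES: C1 is CH–O-senecioate, C2 is CH2, C3 is CH–O-isovalerate, C4 is CMe2, C5 and C6 are the next two CH, C7 is C=O, C8 is =CH, C9 is =C(CH3), C10 is the last CH, and C11 is the quaternary C–CH3. The core is the cyclobutane C5–C6–C11–C10, and both of its diagonals are bridged: C6/C10 by the enone C7(=O)–C8=C9 (a verbenone-type bicyclo[3.1.1]heptenone), and C5/C11 by C4–C3–C2–C1 (a seven-membered ring). Of the six stereocentres, C5, C6, C10 and C11 are locked together by the cage, so only its absolute sense is free (5S,6R,10R,11R; ketone on the C6 side, C11 methyl towards the enone). C1 (R) and C3 (R) are the ends of an anti-1,3-diol, each next to a quaternary carbon, with the C1 oxygen on the C6/C7 side. The sensitive groups are the strained cyclobutane (acid invites Wagner–Meerwein shifts to the bornane-type skeleton), the enone, and two different esters on similar hindered 1,3-related alcohols (the senecioate deconjugates, and both can migrate under base). The synthesis is hard for three reasons: a cyclobutane bridged across both diagonals is the "crossed" product of any [2+2] reaction; C4 and C11 make almost every substitution-type closure neopentyl or tertiary; and the cage must be made as one enantiomer in register with C1 and C3. The plan is built on one feature: ketone C7 sits on cyclobutane carbon C6, C6 is bonded to quaternary C11, and C6–C7–C8–C9–C10–C11 is a cyclohexenone. Read backwards, this is the product of a 1,2-shift of C11 from a carbinol carbon C7 to C6, and the ring it comes from (cyclopentene C7–C8–C9–C10–C11 bridged by C6–C5) is a norbornene, that is, a Diels–Alder adduct.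

## Retrosynthetic reasoning

**18 ⇒ 17 (C6–C11 cut, C7–C11 rejoined).** The bond C6–C11 is cut and C11 is returned to C7, which then carries a silyloxy group, while C6 carries a triflate. This single disconnection removes the cyclobutane, the six-membered enone ring and the strain, and leaves the bridgehead-oxygenated norbornene 17. The forward reaction must move C11 (not the vinyl carbon C8) from C7 to C6, so the nucleofuge on C6 must be endo, anti-periplanar to C7–C11.

**17 ⇒ 16 ⇒ 15 (C6–O from C6–B).** The endo C6–O bond is traced to an endo C6–B bond, because C–B oxidation is retentive and tolerates alkenes. Boron is chosen because an (E)-alkenylboronate is a usable dienophile whose geometry translates directly into the endo position.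

**15 ⇒ 14 ⇒ 13 (retro-Diels–Alder, C5–C10 and C6–C7 cut).** The norbornene falls apart into a 1-siloxycyclopentadiene and the tethered alkenylboronate. The diene is the γ-enol ether of cyclopentenone 13, and because C11 is quaternary there is only one way to enolise and no 1,5-H shift. The tether C1–C4 becomes the seven-membered ring. The gain is a tricycle with five cage stereocentres from a monocyclic ketone; the forward reaction has to deliver only the regiochemistry (C6 to C7), since face, exo tether and endo boron are enforced.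

**13 ⇒ 12 ⇒ 11 ⇒ 10 (ester C–O bonds).** Both esters are installed before the cage is built, while the two oxygens are chemically distinct (C1–OH free, C3–O-PMB). No later step is basic, and the quaternary C11 rules out β-elimination of the β-acyloxy ketone.

**10 ⇒ 9 (C11–CH3).** The quaternary centre is made by methylating the dianion of the β-hydroxy ketone. The chelate transfers the configuration of C1 to C11, and both C11 epimers of 9 converge.

**9 ⇒ 6 + 8 (C11–C1).** A Mukaiyama aldol joins the ring to the chain and sets C1 anti to C3 by 1,3-induction from the β-alkoxy aldehyde.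

**6 ⇒ 5 ⇒ 4 ⇒ 3 ⇒ 1 + 2.** The aldehyde is released from its acetal, the C6–B bond comes from dehydrogenative borylation of a terminal alkene, the PMB ether from the carbinol, and the C3–C4 bond with the only reagent-controlled stereocentre (C3) from an enantioselective tert-prenylation of 1 with allene 2. Diene 8 comes from enone 7.

## Alternatives that were turned down

**Alternative 1:** the textbook [2+2]. Both cyclobutane bonds C6–C11 and C5–C10 are cut. The forward key step is a transannular enone–alkene photocycloaddition of the eleven-membered trienone A1 (enone C7(=O)–C6=C5 with C10=C11). It was turned down for these reasons: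
- Because both diagonals of the cyclobutane are bridged, every [2+2] retron places the two alkenes in one medium ring, and the required pairing is the crossed one.
- A triplet enone closes 1,5 first (C6 to C10), which leads to the parallel bicyclo[3.2.0] adduct.
- The cross-conjugated trienone would scramble its alkene geometry on irradiation, so nothing controls C5, C6, C10, C11 or the register of the cage with C1/C3.
- A1, with two stereocentres and three defined alkenes in an eleven-membered ring, would cost more steps than the whole present route.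

**Alternative 2:** intramolecular enolate alkylation, the classical closure of pinane-type cyclobutanes. The bond C5–C6 is cut, and the α′-enolate of the cis-fused keto tosylate A2 would displace the C5 sulfonate (4-exo-tet). It was turned down for these reasons:
- C5 is secondary and flanked by the quaternary C4, so the displacement is a neopentyl SN2 reaction inside a seven-membered ring; E2 and O-alkylation should win.
- The other α-bond, C6–C11, would need substitution at a tertiary carbon.
- γ-Deprotonation of the enone and the base-labile esters interfere.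
- A2 already carries five of the six stereocentres on a 6–7 system, so the precursor is no simpler than the product.

**Alternative 3:** oxidative enolate coupling. The bond C6–C11 is cut as a union of two enolate carbons (1,4-dicarbonyl retron C7(=O)–C6–C11–C1(=O)). Double deprotonation of diketone A3 and one-electron oxidation would close the cyclobutane and create C11, convergent at C11. It was turned down for these reasons:
- A four-membered ring with a new quaternary carbon must outrun intermolecular coupling and α-oxidation.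
- Enolisation competes at C2 and at the γ-position C10.
- The C3 ester is β to the C1 ketone and would be eliminated under the basic conditions.
- C1 would afterwards need a face-selective reduction in the presence of the enone.
- A3 needs a synthesis about as long as the whole present route.

Key step: step 13

Remark on the chemistry (assumptions): in step 1 the antipode of the SEGPHOS ligand is used that gives the (R)-carbinol, the sense being taken from the accepted model of this catalyst class. Abbreviations: Bpin = 4,4,5,5-tetramethyl-1,3,2-dioxaborolan-2-yl, PMB = 4-methoxybenzyl, TBS = tert-butyldimethylsilyl.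

## Route

Step 1
Reactants: 1 3,3-diethoxypropan-1-ol; 2 3-methylbuta-1,2-diene
Product: 3 (3R)-1,1-diethoxy-4,4-dimethylhex-5-en-3-ol
Conditions: [Ir(cod)Cl]2 (cat.), SEGPHOS (cat.), 4-chloro-3-nitrobenzoic acid (cat.), Cs2CO3 (cat.), THF, 60 °C
Reagents that add atoms: none
Why: Iridium-catalysed transfer-hydrogenative carbonyl tert-prenylation: the alcohol is dehydrogenated to the aldehyde, the allene is hydrometallated to a 1,1-dimethylallyl-iridium species, and this adds through its substituted terminus inside the chiral complex, forming C3–C4 and the C3 stereocentre (R, catalyst control) without by-product.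

Step 2
Reactants: 3 (3R)-1,1-diethoxy-4,4-dimethylhex-5-en-3-ol
Product: 4 1-({[(3R)-1,1-diethoxy-4,4-dimethylhex-5-en-3-yl]oxy}methyl)-4-methoxybenzene
Conditions: NaH, PMBCl, n-Bu4NI (cat.), DMF, 0 °C to rt
Reagents that add atoms: 4-methoxybenzyl chloride, COc1ccc(CCl)cc1
Why: Williamson etherification of the hindered alkoxide; PMB is chosen because a β-PMB-oxy aldehyde gives strong 1,3-anti induction in step 6 and is later removed oxidatively without touching esters, enone or boronate.

Step 3
Reactants: 4 1-({[(3R)-1,1-diethoxy-4,4-dimethylhex-5-en-3-yl]oxy}methyl)-4-methoxybenzene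
Product: 5 2-[(1E,4R)-6,6-diethoxy-4-[(4-methoxyphenyl)methoxy]-3,3-dimethylhex-1-en-1-yl]-4,4,5,5-tetramethyl-1,3,2-dioxaborolane
Conditions: B2pin2, trans-[RhCl(CO)(PPh3)2] (cat.), toluene/MeCN 3:1, 80 °C
Reagents that add atoms: bis(pinacolato)diboron, CC1(C)OB(OC1(C)C)B1OC(C)(C)C(C)(C)O1
Why: Rhodium-catalysed dehydrogenative borylation of a terminal alkene (boryl insertion, then β-hydride elimination); the quaternary allylic carbon C4 excludes chain walking, and the elimination should give the (E)-alkenylboronate, whose geometry later fixes the endo position of the nucleofuge.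

Step 4
Reactants: 5 2-[(1E,4R)-6,6-diethoxy-4-[(4-methoxyphenyl)methoxy]-3,3-dimethylhex-1-en-1-yl]-4,4,5,5-tetramethyl-1,3,2-dioxaborolane
Product: 6 (3R,5E)-3-[(4-methoxyphenyl)methoxy]-4,4-dimethyl-6-Bpin-hex-5-enal
Conditions: p-TsOH·H2O (cat.), THF/H2O, rt
Reagents that add atoms: water, O
Why: Acid-catalysed acetal hydrolysis; the pinacol boronate and the PMB ether are stable to dilute aqueous acid, and the β-alkoxy aldehyde is used crude to avoid β-elimination.

Step 5
Reactants: 7 3-methylcyclopent-2-en-1-one
Product: 8 4-methyl-2-[(trimethylsilyl)oxy]cyclopenta-1,3-diene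
Conditions: LDA, THF, −78 °C; TMSCl; non-aqueous work-up, used at once
Reagents that add atoms: chlorotrimethylsilane, C[Si](C)(C)Cl
Why: Kinetic deprotonation of the enone at the α′ carbon (the future C11) and O-silylation give the cross-conjugated 2-siloxydiene, the nucleophile for the Mukaiyama aldol.

Step 6
Reactants: 6 (3R,5E)-3-[(4-methoxyphenyl)methoxy]-4,4-dimethyl-6-Bpin-hex-5-enal; 8 4-methyl-2-[(trimethylsilyl)oxy]cyclopenta-1,3-diene
Product: 9 5-[(1R,3R,5E)-1-hydroxy-3-[(4-methoxyphenyl)methoxy]-4,4-dimethyl-6-Bpin-hex-5-en-1-yl]-3-methylcyclopent-2-en-1-one (both epimers at ring C5)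
Conditions: BF3·OEt2, CH2Cl2, −78 °C; aq. NaHCO3
Reagents that add atoms: none
Why: Mukaiyama aldol addition through an open transition state forms C11–C1; with a β-alkoxy aldehyde and BF3 the enol silane attacks the face of the dipole-minimised conformer, which should give the 1,3-anti (1R,3R) carbinol, while the C11–H centre stays a mixture that step 7 erases.

Step 7
Reactants: 9 5-[(1R,3R,5E)-1-hydroxy-3-[(4-methoxyphenyl)methoxy]-4,4-dimethyl-6-Bpin-hex-5-en-1-yl]-3-methylcyclopent-2-en-1-one
Product: 10 (5S)-5-[(1R,3R,5E)-1-hydroxy-3-[(4-methoxyphenyl)methoxy]-4,4-dimethyl-6-Bpin-hex-5-en-1-yl]-3,5-dimethylcyclopent-2-en-1-one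
Conditions: LDA (2.3 equiv), THF, −78 °C; MeI, DMPU, −78 to −45 °C; AcOH quench at −78 °C
Reagents that add atoms: iodomethane, CI
Why: Fráter–Seebach-type alkylation: the dianion is a lithium chelate between the enolate and alkoxide oxygens in which MeI attacks C11 anti to the C2 chain, so the quaternary centre (5S, methyl anti to the C1 oxygen) should form from either C11 epimer; the dianion can undergo neither retro-aldol cleavage nor elimination.

Step 8
Reactants: 10 (5S)-5-[(1R,3R,5E)-1-hydroxy-3-[(4-methoxyphenyl)methoxy]-4,4-dimethyl-6-Bpin-hex-5-en-1-yl]-3,5-dimethylcyclopent-2-en-1-one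
Product: 11 (1R,3R,5E)-1-[(1S)-1,4-dimethyl-2-oxocyclopent-3-en-1-yl]-3-[(4-methoxyphenyl)methoxy]-4,4-dimethyl-6-Bpin-hex-5-en-1-yl 3-methylbut-2-enoate
Conditions: 3-methylbut-2-enoyl chloride, pyridine, DMAP (cat.), CH2Cl2, 0 °C to rt
Reagents that add atoms: 3-methylbut-2-enoyl chloride, CC(C)=CC(Cl)=O
Why: DMAP-assisted acylation of the neopentyl-type C1 alcohol; pyridine instead of a trialkylamine limits vinylketene formation and deconjugation of the senecioyl group, and the quaternary C11 makes β-elimination of the new β-acyloxy ketone impossible.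

Step 9
Reactants: 11 (1R,3R,5E)-1-[(1S)-1,4-dimethyl-2-oxocyclopent-3-en-1-yl]-3-[(4-methoxyphenyl)methoxy]-4,4-dimethyl-6-Bpin-hex-5-en-1-yl 3-methylbut-2-enoate
Product: 12 (1R,3R,5E)-1-[(1S)-1,4-dimethyl-2-oxocyclopent-3-en-1-yl]-3-hydroxy-4,4-dimethyl-6-Bpin-hex-5-en-1-yl 3-methylbut-2-enoate
Conditions: DDQ, CH2Cl2/pH 7 buffer, 0 °C
Reagents that add atoms: none
Why: Oxidative PMB cleavage (hydride abstraction by DDQ, hydrolysis of the oxocarbenium ion); the neutral buffered medium should suppress 1,3-migration of the senecioate to the freed C3 hydroxyl.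

Step 10
Reactants: 12 (1R,3R,5E)-1-[(1S)-1,4-dimethyl-2-oxocyclopent-3-en-1-yl]-3-hydroxy-4,4-dimethyl-6-Bpin-hex-5-en-1-yl 3-methylbut-2-enoate
Product: 13 (1R,3R,5E)-1-[(1S)-1,4-dimethyl-2-oxocyclopent-3-en-1-yl]-4,4-dimethyl-3-[(3-methylbutanoyl)oxy]-6-Bpin-hex-5-en-1-yl 3-methylbut-2-enoate
Conditions: 3-methylbutanoyl chloride, pyridine, DMAP (cat.), CH2Cl2, 0 °C
Reagents that add atoms: 3-methylbutanoyl chloride, CC(C)CC(Cl)=O
Why: Acylation of the C3 alcohol, run cold and fast so that acylation outpaces acyl migration; from here on the two oxygens carry their final, different esters and no later step is basic enough to exchange them.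

Step 11
Reactants: 13 (1R,3R,5E)-1-[(1S)-1,4-dimethyl-2-oxocyclopent-3-en-1-yl]-4,4-dimethyl-3-[(3-methylbutanoyl)oxy]-6-Bpin-hex-5-en-1-yl 3-methylbut-2-enoate
Product: 15 (3R,5R)-8-endo-Bpin-9-[(tert-butyldimethylsilyl)oxy]-2,6,6,11-tetramethyl-5-[(3-methylbutanoyl)oxy]tricyclo[5.4.0.0^{2,9}]undec-10-en-3-yl 3-methylbut-2-enoate, via silyl dienol ether 14 (not isolated)
Conditions: TBSOTf, Et3N, CH2Cl2, 0 °C; evaporate; toluene (high dilution), BHT, 110 °C, sealed tube
Reagents that add atoms: tert-butyldimethylsilyl trifluoromethanesulfonate, CC(C)(C)[Si](C)(C)OS(=O)(=O)C(F)(F)F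
Why: Soft γ-enolisation (the quaternary C11 leaves only C10–H in the ring, and any exocyclic isomer cannot cycloadd and should equilibrate) gives the 1-siloxycyclopentadiene 14, which cannot undergo 1,5-H shifts. In the intramolecular Diels–Alder reaction the four-atom tether (helped by the Thorpe–Ingold effect of C4 and C11) forces addition to the diene face syn to C1 and puts C4 exo, and the (E) geometry then puts boron endo. The donor at C7 directs the boron-bearing C6 to C7 (ortho rule, reinforced by the hindered C5 bonding to the unsubstituted terminus C10), so C5, C6, C7 and C10 are set in one step.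

Step 12
Reactants: 15 (3R,5R)-8-endo-Bpin-9-[(tert-butyldimethylsilyl)oxy]-2,6,6,11-tetramethyl-5-[(3-methylbutanoyl)oxy]tricyclo[5.4.0.0^{2,9}]undec-10-en-3-yl 3-methylbut-2-enoate
Product: 16 (3R,5R)-9-[(tert-butyldimethylsilyl)oxy]-8-endo-hydroxy-2,6,6,11-tetramethyl-5-[(3-methylbutanoyl)oxy]tricyclo[5.4.0.0^{2,9}]undec-10-en-3-yl 3-methylbut-2-enoate
Conditions: NaBO3·4H2O, THF/H2O, rt
Reagents that add atoms: sodium perborate, [Na+].[Na+].O[B-]1(O)OO[B-](O)(O)OO1
Why: Oxidation of the secondary alkylboronate by 1,2-migration of carbon from boron to oxygen proceeds with retention, so the hydroxyl is endo; perborate is mild enough for the esters, the alkenes and the silyl ether.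

Step 13
Reactants: 16 (3R,5R)-9-[(tert-butyldimethylsilyl)oxy]-8-endo-hydroxy-2,6,6,11-tetramethyl-5-[(3-methylbutanoyl)oxy]tricyclo[5.4.0.0^{2,9}]undec-10-en-3-yl 3-methylbut-2-enoate
Product: 18 (1R,2R,3R,5R,7S,8R)-2,6,6,11-tetramethyl-5-[(3-methylbutanoyl)oxy]-9-oxotricyclo[5.4.0.0^{2,8}]undec-10-en-3-yl 3-methylbut-2-enoate (the target), via endo triflate 17 (not isolated)
Conditions: Tf2O, 2,6-di-tert-butyl-4-methylpyridine, CH2Cl2, −78 to 0 °C
Reagents that add atoms: none
Why: O-Triflation of the endo C6 hydroxyl gives 17; as the triflate leaves, the anti-periplanar C7–C11 bond migrates to C6 under the push of the silyloxy lone pair, and the resulting O-silyl oxocarbenium ion (also an allyl cation through C8=C9–CH3) loses its silyl group to triflate to give the enone. The closest known reaction type is the pinacol-type (semipinacol) 1,2-shift of β-sulfonyloxy silyl ethers and alcohols, in particular the bridge shift that turns 1-alkoxybicyclo[2.2.2]oct-5-en-2-yl sulfonates into bicyclo[3.2.1]octenones, and the Tiffeneau–Demjanov-type one-carbon ring expansion of cycloalkanols. Two rings change at once by the same 1,2-shift (an intramolecular displacement at C6 by the C7–C11 σ bond): the cyclopentene C7–C8–C9–C10–C11 expands to the cyclohexenone C6–C7–C8–C9–C10–C11, and the cyclopentane C5–C6–C7–C11–C10 contracts to the cyclobutane C5–C6–C11–C10. C6 is inverted (C11 enters anti to the endo triflate) and C11 migrates with retention, so the configurations at C5, C6, C10 and C11 follow from the cycloadduct and are the only ones the cage allows, while C1 and C3 are untouched. The selectivity needed is migration of the bridge carbon C11 and not of the vinyl carbon C8; it is secured by the endo triflate, which is anti-periplanar to C7–C11, gauche to C7–C8 and not aligned for π-participation by C8=C9. E2 is blocked because the only hydrogen on C5 is syn to the triflate, and SN2 is blocked by the cage. The strain gained (bornane-type to pinane-type) should be outweighed by formation of the conjugated C=O and loss of TBSOTf.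

## Compound list

1 | 3,3-diethoxypropan-1-ol | OCCC(OCC)OCC | starting material
2 | 3-methylbuta-1,2-diene | CC(C)=C=C | starting material
3 | (3R)-1,1-diethoxy-4,4-dimethylhex-5-en-3-ol | CCOC(OCC)C[C@@H](O)C(C)(C)C=C | intermediate
4 | 1-({[(3R)-1,1-diethoxy-4,4-dimethylhex-5-en-3-yl]oxy}methyl)-4-methoxybenzene | CCOC(OCC)C[C@@H](OCc1ccc(OC)cc1)C(C)(C)C=C | intermediate
5 | 2-[(1E,4R)-6,6-diethoxy-4-[(4-methoxyphenyl)methoxy]-3,3-dimethylhex-1-en-1-yl]-4,4,5,5-tetramethyl-1,3,2-dioxaborolane | CCOC(OCC)C[C@@H](OCc1ccc(OC)cc1)C(C)(C)/C=C/B1OC(C)(C)C(C)(C)O1 | intermediate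
6 | (3R,5E)-3-[(4-methoxyphenyl)methoxy]-4,4-dimethyl-6-Bpin-hex-5-enal | O=CC[C@@H](OCc1ccc(OC)cc1)C(C)(C)/C=C/B1OC(C)(C)C(C)(C)O1 | intermediate
7 | 3-methylcyclopent-2-en-1-one | CC1=CC(=O)CC1 | starting material
8 | 4-methyl-2-[(trimethylsilyl)oxy]cyclopenta-1,3-diene | CC1=CC(O[Si](C)(C)C)=CC1 | intermediate
9 | 5-[(1R,3R,5E)-1-hydroxy-3-[(4-methoxyphenyl)methoxy]-4,4-dimethyl-6-Bpin-hex-5-en-1-yl]-3-methylcyclopent-2-en-1-one (both epimers at ring C5) | CC1=CC(=O)C(C1)[C@H](O)C[C@@H](OCc2ccc(OC)cc2)C(C)(C)/C=C/B3OC(C)(C)C(C)(C)O3 | intermediate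
10 | (5S)-5-[(1R,3R,5E)-1-hydroxy-3-[(4-methoxyphenyl)methoxy]-4,4-dimethyl-6-Bpin-hex-5-en-1-yl]-3,5-dimethylcyclopent-2-en-1-one | O=C1C=C(C)C[C@@]1(C)[C@H](O)C[C@@H](OCc2ccc(OC)cc2)C(C)(C)/C=C/B3OC(C)(C)C(C)(C)O3 | intermediate
11 | (1R,3R,5E)-1-[(1S)-1,4-dimethyl-2-oxocyclopent-3-en-1-yl]-3-[(4-methoxyphenyl)methoxy]-4,4-dimethyl-6-Bpin-hex-5-en-1-yl 3-methylbut-2-enoate | O=C1C=C(C)C[C@@]1(C)[C@H](OC(=O)C=C(C)C)C[C@@H](OCc2ccc(OC)cc2)C(C)(C)/C=C/B3OC(C)(C)C(C)(C)O3 | intermediate
12 | (1R,3R,5E)-1-[(1S)-1,4-dimethyl-2-oxocyclopent-3-en-1-yl]-3-hydroxy-4,4-dimethyl-6-Bpin-hex-5-en-1-yl 3-methylbut-2-enoate | O=C1C=C(C)C[C@@]1(C)[C@H](OC(=O)C=C(C)C)C[C@@H](O)C(C)(C)/C=C/B3OC(C)(C)C(C)(C)O3 | intermediate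
13 | (1R,3R,5E)-1-[(1S)-1,4-dimethyl-2-oxocyclopent-3-en-1-yl]-4,4-dimethyl-3-[(3-methylbutanoyl)oxy]-6-Bpin-hex-5-en-1-yl 3-methylbut-2-enoate | O=C1C=C(C)C[C@@]1(C)[C@H](OC(=O)C=C(C)C)C[C@@H](OC(=O)CC(C)C)C(C)(C)/C=C/B3OC(C)(C)C(C)(C)O3 | intermediate
14 | (1R,3R,5E)-1-[(1S)-2-[(tert-butyldimethylsilyl)oxy]-1,4-dimethylcyclopenta-2,4-dien-1-yl]-4,4-dimethyl-3-[(3-methylbutanoyl)oxy]-6-Bpin-hex-5-en-1-yl 3-methylbut-2-enoate | CC(C)(C)[Si](C)(C)OC1=CC(C)=C[C@@]1(C)[C@H](OC(=O)C=C(C)C)C[C@@H](OC(=O)CC(C)C)C(C)(C)/C=C/B3OC(C)(C)C(C)(C)O3 | intermediate (not isolated)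
15 | (3R,5R)-8-endo-Bpin-9-[(tert-butyldimethylsilyl)oxy]-2,6,6,11-tetramethyl-5-[(3-methylbutanoyl)oxy]tricyclo[5.4.0.0^{2,9}]undec-10-en-3-yl 3-methylbut-2-enoate (boron syn to the C10=C11 bridge, C3–C6 chain exo) | CC(C)=CC(=O)O[C@@H]1C[C@@H](OC(=O)CC(C)C)C(C)(C)[C@@H]2[C@@H](B4OC(C)(C)C(C)(C)O4)[C@@]3(O[Si](C)(C)C(C)(C)C)C=C(C)[C@@H]2[C@]31C | intermediate
16 | (3R,5R)-9-[(tert-butyldimethylsilyl)oxy]-8-endo-hydroxy-2,6,6,11-tetramethyl-5-[(3-methylbutanoyl)oxy]tricyclo[5.4.0.0^{2,9}]undec-10-en-3-yl 3-methylbut-2-enoate | CC(C)=CC(=O)O[C@@H]1C[C@@H](OC(=O)CC(C)C)C(C)(C)[C@@H]2[C@@H](O)[C@@]3(O[Si](C)(C)C(C)(C)C)C=C(C)[C@@H]2[C@]31C | intermediate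
17 | (3R,5R)-9-[(tert-butyldimethylsilyl)oxy]-2,6,6,11-tetramethyl-5-[(3-methylbutanoyl)oxy]-8-endo-[(trifluoromethanesulfonyl)oxy]tricyclo[5.4.0.0^{2,9}]undec-10-en-3-yl 3-methylbut-2-enoate | CC(C)=CC(=O)O[C@@H]1C[C@@H](OC(=O)CC(C)C)C(C)(C)[C@@H]2[C@@H](OS(=O)(=O)C(F)(F)F)[C@@]3(O[Si](C)(C)C(C)(C)C)C=C(C)[C@@H]2[C@]31C | intermediate (not isolated)
18 | (1R,2R,3R,5R,7S,8R)-2,6,6,11-tetramethyl-5-[(3-methylbutanoyl)oxy]-9-oxotricyclo[5.4.0.0^{2,8}]undec-10-en-3-yl 3-methylbut-2-enoate (CNP0335239.1) | CC(C)=CC(=O)O[C@@H]1C[C@@H](OC(=O)CC(C)C)C(C)(C)[C@@H]2[C@H]3C(=O)C=C(C)[C@@H]2[C@]31C | target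

## Step count and least certain steps

Total step count: 13. Longest linear sequence: 12 steps (steps 1–4, then 6–13); step 5 is a one-step side branch.

**Step 13 (key step).** The most likely failure is loss of stereoelectronic control. If the hindered triflate ionises to a free cation before C11 moves, the vinyl carbon C8 can shift instead, or the senecioate carbonyl at C1 can participate from the exo face; the triflate may also fail to form next to the bridgehead silyl ether. The fallback drives the shift from a metal alkoxide instead of relying on ionisation. It sets out from 16: MsCl/pyridine should give the endo mesylate F1, and HF·pyridine should free the bridgehead hydroxyl to give the hydroxy mesylate F2. Et3Al (CH2Cl2, −78 to 0 °C) then forms the aluminium alkoxide and promotes the concerted anti 1,2-shift (organoaluminium-promoted pinacol-type rearrangement of a β-mesyloxy alcohol), which leaves no cationic character at C6. The fallback comes back to the route at 18. If no bridge shift can be realised at all, the cage would have to be closed photochemically as in Alternative 1.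

**Step 11.** The most likely failure is a slow cycloaddition: the pinacol boronate is only weakly activating and is bulky next to the bridgehead silyl ether, so the silyl dienol ether may be lost by desilylation at the temperature needed, or regiocontrol may erode. The fallback carries the nucleofuge itself through the cycloaddition instead of a boron placeholder, so that regiochemistry rests on sterics alone (C5 to the unsubstituted terminus C10). It sets out from 13: stereoretentive halodeboronation with NBS (MeCN, 0 °C) should give the (E)-alkenyl bromide F3. TBSOTf/Et3N should give its silyl dienol ether F4, which is heated without isolation to the endo bromide cycloadduct F5. Silver triflate with 2,6-di-tert-butyl-4-methylpyridine then removes bromide with the same 1,2-shift of C11, so the fallback comes back at 18 and saves the oxidation step.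

**Step 7.** The most likely failure is retro-aldol cleavage of the lithium aldolate before the second deprotonation, γ- instead of α′-deprotonation, or poor facial selectivity if the chelate is not maintained. The fallback brings the methyl group in with the nucleophile. It sets out from 7: LDA/MeI should give 3,5-dimethylcyclopent-2-en-1-one F6, and LDA/TMSCl its tetrasubstituted silyl dienol ether F7. A BF3-mediated Mukaiyama aldol of F7 with aldehyde 6 then forms C11 and C1 together, coming back at 10; the C1/C11 relationship then rests on an open transition state and may need chromatographic separation.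

**Step 3.** The most likely failure is hydroboration of the alkene by the pinacolborane that the reaction generates, or hydrogenation, in place of dehydrogenative borylation. The fallback builds the alkenylboronate by carbonyl olefination. It sets out from 4: Lemieux–Johnson cleavage (OsO4 cat., NaIO4, 2,6-lutidine) should give the aldehyde F8, and Takai–Utimoto-type boron olefination (CrCl2, Cl2CHBpin, LiI, THF) should give the (E)-alkenylboronate, coming back at 5.

## Further compounds

F1 | step 13 | (3R,5R)-9-[(tert-butyldimethylsilyl)oxy]-8-endo-[(methanesulfonyl)oxy]-2,6,6,11-tetramethyl-5-[(3-methylbutanoyl)oxy]tricyclo[5.4.0.0^{2,9}]undec-10-en-3-yl 3-methylbut-2-enoate | CC(C)=CC(=O)O[C@@H]1C[C@@H](OC(=O)CC(C)C)C(C)(C)[C@@H]2[C@@H](OS(C)(=O)=O)[C@@]3(O[Si](C)(C)C(C)(C)C)C=C(C)[C@@H]2[C@]31C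
F2 | step 13 | (3R,5R)-9-hydroxy-8-endo-[(methanesulfonyl)oxy]-2,6,6,11-tetramethyl-5-[(3-methylbutanoyl)oxy]tricyclo[5.4.0.0^{2,9}]undec-10-en-3-yl 3-methylbut-2-enoate | CC(C)=CC(=O)O[C@@H]1C[C@@H](OC(=O)CC(C)C)C(C)(C)[C@@H]2[C@@H](OS(C)(=O)=O)[C@@]3(O)C=C(C)[C@@H]2[C@]31C
F3 | step 11 | (1R,3R,5E)-6-bromo-1-[(1S)-1,4-dimethyl-2-oxocyclopent-3-en-1-yl]-4,4-dimethyl-3-[(3-methylbutanoyl)oxy]hex-5-en-1-yl 3-methylbut-2-enoate | O=C1C=C(C)C[C@@]1(C)[C@H](OC(=O)C=C(C)C)C[C@@H](OC(=O)CC(C)C)C(C)(C)/C=C/Br
F4 | step 11 | (1R,3R,5E)-6-bromo-1-[(1S)-2-[(tert-butyldimethylsilyl)oxy]-1,4-dimethylcyclopenta-2,4-dien-1-yl]-4,4-dimethyl-3-[(3-methylbutanoyl)oxy]hex-5-en-1-yl 3-methylbut-2-enoate | CC(C)(C)[Si](C)(C)OC1=CC(C)=C[C@@]1(C)[C@H](OC(=O)C=C(C)C)C[C@@H](OC(=O)CC(C)C)C(C)(C)/C=C/Br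
F5 | step 11 | (3R,5R)-8-endo-bromo-9-[(tert-butyldimethylsilyl)oxy]-2,6,6,11-tetramethyl-5-[(3-methylbutanoyl)oxy]tricyclo[5.4.0.0^{2,9}]undec-10-en-3-yl 3-methylbut-2-enoate | CC(C)=CC(=O)O[C@@H]1C[C@@H](OC(=O)CC(C)C)C(C)(C)[C@@H]2[C@@H](Br)[C@@]3(O[Si](C)(C)C(C)(C)C)C=C(C)[C@@H]2[C@]31C
F6 | step 7 | 3,5-dimethylcyclopent-2-en-1-one | CC1=CC(=O)C(C)C1
F7 | step 7 | 1,4-dimethyl-2-[(trimethylsilyl)oxy]cyclopenta-1,3-diene | CC1=CC(O[Si](C)(C)C)=C(C)C1
F8 | step 3 | (3R)-5,5-diethoxy-3-[(4-methoxyphenyl)methoxy]-2,2-dimethylpentanal | CCOC(OCC)C[C@@H](OCc1ccc(OC)cc1)C(C)(C)C=O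
A1 | alternative 1 | (2E,4E,6R,8R,10E)-3,5,9,9-tetramethyl-8-[(3-methylbutanoyl)oxy]-1-oxocycloundeca-2,4,10-trien-6-yl 3-methylbut-2-enoate | CC(C)=CC(=O)O[C@@H]1C[C@@H](OC(=O)CC(C)C)C(C)(C)/C=C/C(=O)/C=C(C)/C=C1\C
A2 | alternative 2 | cis-fused 1,5,5,8-tetramethyl-4-[(3-methylbutanoyl)oxy]-6-[(4-methylbenzenesulfonyl)oxy]-10-oxobicyclo[5.4.0]undec-8-en-2-yl 3-methylbut-2-enoate (sulfonate anti to the incoming enolate carbon) | CC(C)=CC(=O)O[C@@H]1C[C@@H](OC(=O)CC(C)C)C(C)(C)[C@@H](OS(=O)(=O)c2ccc(C)cc2)[C@@H]3C(C)=CC(=O)C[C@@]31C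
A3 | alternative 3 | cis-fused 2,6,6,11-tetramethyl-3,9-dioxobicyclo[5.4.0]undec-10-en-5-yl 3-methylbutanoate (C2 epimers) | O=C1C[C@@H](OC(=O)CC(C)C)C(C)(C)[C@@H]2CC(=O)C=C(C)[C@@H]2C1C
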